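Two of us read these runs and part over the hot flask.

the same everywhere: J 25 mM (held)
- Thursday's: X 0.56 M; temperature 55 °C; run made earlier
- Sunday's: X 0.88 M; temperature 80 °C; run made earlier
- maple: X 0.40 M; temperature 60 °C; time 6.0 min
- elm: X 0.40 M; temperature 100 °C; time 6.0 min
- birch: X 0.40 M; temperature 80 °C; time 6.0 min

- Thursday's (time / min: G / %): 0.333: 0; 1.00: 2; 1.50: 5; 2.50: 9; 4.00: 10; 5.00: 13; 6.00: 15
- Sunday's (time / s: G / %): 12.0: 0; 15.0: 0; 20.0: 1; 30.0: 2; 60.0: 4; 80.0: 10; 120: 11

(readings scatter by 1.5 percentage points)

* the flask with the highest amount of G, in percent of the X charged ("all alike" if they lie within 1.5 percentage points) (maple / elm / birch / all alike)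
* final G, as a percentage of the X charged, in maple
* final G, as a percentage of the X charged, in elm
* final G, as a percentage of the X charged, in birch

- at the start none of J is in solution

The forecast reckons on the condition of a rate first order in X while calling the order unresolved, and I make the same assumption for my reckoning: with J held, I take a molecule of X to have a steady chance per minute of reacting (pseudo-first-order), so that I can carry percentages from one charge of X to another. The forecast reaches its numbers by allowing for the lag and the depletion of X, while I hold that G, a mono adduct, can take the gas again at the same chance. Following one molecule, with exposure θ as chance per minute times minutes, I expect G to stand at θ·exp(−θ), which tops out at exposure one with 36.8%.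

I start each clock at the last zero reading, 0.333 min on Thursday and 15.0 s on Sunday. Thursday's 15% at 6.00 min gives an exposure of 0.179 and a chance of 0.0315 min⁻¹. Sunday's 10% at 80.0 s gives 0.112 and 0.103 min⁻¹, so the chance grows by a factor of 3.27 between those temperatures, as far as such scattered readings show. Growing at that steady pace with temperature, the chance per minute of a molecule in maple is 0.0399 min⁻¹.

At 6.0 min my exposures are 0.240 in maple, 0.619 in birch and 1.60 in elm, which is beyond the top. That gives me 18.9%, 33.3% and 32.3%, so I call birch and elm alike.

The forecast says elm, with 16% in maple, 45% in elm and 30% in birch, adding that “G could react further, so the hot flasks are uncertain”.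

The simulation gives birch, with 18.5% in maple, 17.5% in elm and 26.2% in birch, so neither call stands. Elm had already turned, with G at 18.9% at 3.00 min and 17.5% at 6.00 min, beside Q at 38.3%. The forecast's view keeps the region of small exposure: in maple, at 0.240, the one-step reckoning and mine lie 2.4 percentage points apart.

    X + D → G (k = 21.0 M⁻¹ min⁻¹, Ea = 60.0 kJ mol⁻¹)
    D + G → Z (k = 20.0 M⁻¹ min⁻¹, Ea = 58.0 kJ mol⁻¹)
    X + G → Q (k = 1.30 M⁻¹ min⁻¹, Ea = 90.0 kJ mol⁻¹)
    J ⇌ D, rate k4*(csat - [D]) (kL = 4.20 min⁻¹)
    X ⇌ E (K = 0.220, k = 0.170 min⁻¹, Ea = 118 kJ mol⁻¹, ΔH = −35.0 kJ mol⁻¹)
    (constants at 100 °C)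

For maple left until 25 min, the carried chance gives an exposure of 0.998, about the top, so G near 36.8%. The computed flask holds 31.0% G, with 29.0% X and 27.6% Z.

The runs come from a simulation for an exercise, and the scatter is random.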